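**Retrosynthetic overview**
1. Polyene: two Wittig disconnections (C11=C12, then C11'=C12') give all-E C10 trienedial and two C15 phosphonium salts that already carry the myristate (β end) and the palmitate (ε end).
2. Each C15 salt comes from a 3-acyloxy-ionone (vinyl Grignard, then PPh3·HBr).
3. Ring formation (key): each ring is closed by proton-initiated C1–C6 cation–olefin cyclisation of an acyclic 3-acyloxy "pseudoionone" ester, as the lycopene cyclases do. The β-ring is formed first (H2SO4, loss of H-6), the ε-ring second (H3PO4, loss of H-4, C6' set from C3' by 1,3-induction); both rings exist before the polyene is built.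
4. One acyclic (S)-carbinol serves both ends: acylation with retention gives the β precursor, Mitsunobu inversion with palmitic acid gives the ε precursor, because 3R and 3'R of the target are spatially opposite.
5. The carbinol comes from (S)-epichlorohydrin, isopropenyl Grignard and acetylide, then Zr-carboalumination/Negishi coupling with (E)-4-chlorobut-3-en-2-one.

Assumptions: (E)-4-chlorobut-3-en-2-one and all-E 2,7-dimethylocta-2,4,6-trienedial are bought; simple organometallic and phosphine reagents are not numbered but given with SMILES on the "Reagents that add atoms" line; carotenoid numbering (primed for the ε half) is used in the explanations.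

**Route**

Step 1
Reactants: 1 (S)-epichlorohydrin
Product: 4 (4S)-2-methylhept-1-en-6-yn-4-ol, via chlorohydrin magnesium alkoxide 2 (not isolated), via (S)-2-(2-methylallyl)oxirane 3 (not isolated)
Conditions: CH2=C(Me)MgBr (1.1 eq), CuI (5 mol%), THF, −40 → 0 °C; then LiC≡CH·en (3 eq), DMSO, 0 °C → rt; aq NH4Cl
Reagents that add atoms: isopropenylmagnesium bromide, C=C(C)[Mg]Br; lithium acetylide–ethylenediamine complex, [Li+].[C-]#C.NCCN
Why: Cu-catalysed Grignard opening of the epoxide CH2, closure of the chloro-alkoxide to the new terminal epoxide and acetylide opening of that epoxide all occur away from the carbinol carbon, so the stereocentre of 1 is carried unchanged into (S)-4.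

Step 2
Reactants: 4 (4S)-2-methylhept-1-en-6-yn-4-ol; 5 (E)-4-chlorobut-3-en-2-one
Product: 7 (3E,5E,8S)-8-hydroxy-6,10-dimethylundeca-3,5,10-trien-2-one, via E-alkenylalane aluminium alkoxide 6 (not isolated)
Conditions: Me3Al (3 eq), Cp2ZrCl2 (0.25 eq), CH2Cl2, 0 °C → rt; strip volatiles; 5 (1.3 eq), Pd(PPh3)4 (5 mol%), ZnCl2 (0.2 eq), THF, 0 °C → rt; aq Rochelle salt
Reagents that add atoms: trimethylaluminium, C[Al](C)C
Why: Negishi Zr-catalysed carboalumination adds Me–Al syn across the alkyne with Al on the terminal carbon, and Pd-catalysed Negishi cross-coupling of this E-alkenylalane with the β-chloroenone retains both olefin geometries to give the (3E,5E)-dienone without touching the carbinol centre.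

Step 3
Reactants: 7 (3E,5E,8S)-8-hydroxy-6,10-dimethylundeca-3,5,10-trien-2-one; 8 tetradecanoyl (myristoyl) chloride
Product: 9 (3E,5E,8S)-6,10-dimethyl-2-oxoundeca-3,5,10-trien-8-yl tetradecanoate
Conditions: pyridine (2 eq), DMAP (5 mol%), CH2Cl2, 0 °C → rt
Reagents that add atoms: none
Why: DMAP-catalysed O-acylation of the unhindered secondary alcohol proceeds with retention and installs the final myristate before ring formation.

Step 4
Reactants: 9 (3E,5E,8S)-6,10-dimethyl-2-oxoundeca-3,5,10-trien-8-yl tetradecanoate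
Product: 10 (1R)-3,5,5-trimethyl-4-[(1E)-3-oxobut-1-en-1-yl]cyclohex-3-en-1-yl tetradecanoate [(3R)-3-(myristoyloxy)-β-ionone]
Conditions: conc. H2SO4 (5 eq), CH2Cl2, −15 → 0 °C, 30 min; ice/NaHCO3
Reagents that add atoms: none
Why: Proton-initiated cation–olefin cyclisation of the pseudoionone → β-ionone type, in which protonation of the isopropenyl group gives the C1 tertiary cation, 6-endo attack of the Δ5 olefin forms C1–C6, and under thermodynamic control in concentrated acid all olefin isomers funnel to the conjugated β-dienone, which removes the C6 stereocentre while the uninvolved C3 centre is now designated R.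

Step 5
Reactants: 10 (3R)-3-(myristoyloxy)-β-ionone
Product: 12 [(2E,4E)-3-methyl-5-[(4R)-2,6,6-trimethyl-4-(tetradecanoyloxy)cyclohex-1-en-1-yl]penta-2,4-dien-1-yl]triphenylphosphonium bromide, via vinylcarbinol magnesium alkoxide 11 (not isolated)
Conditions: CH2=CHMgBr (1.2 eq), THF, −78 °C; then PPh3·HBr (2.5 eq), CH2Cl2, −78 °C → rt; triturate (hexane/EtOAc)
Reagents that add atoms: vinylmagnesium bromide, C=C[Mg]Br; triphenylphosphine hydrobromide, [Br-].c1ccc(cc1)[PH+](c1ccccc1)c1ccccc1
Why: Grignard 1,2-addition to the methyl ketone at −78 °C is much faster than attack on the fatty ester, and the tertiary bis-allylic carbinol then ionises under PPh3·HBr to a pentadienyl cation that PPh3 captures at the unhindered terminus (SN1′ phosphonium salt formation as for vitamin A C15 salts), leaving the ring stereocentre untouched.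

Step 6
Reactants: 12 β-C15 phosphonium bromide; 13 (2E,4E,6E)-2,7-dimethylocta-2,4,6-trienedial (3 eq)
Product: 14 (2E,4E,6E,8E,10E,12E)-2,7,11-trimethyl-13-[(4R)-2,6,6-trimethyl-4-(tetradecanoyloxy)cyclohex-1-en-1-yl]trideca-2,4,6,8,10,12-hexaenal [(3R)-3-(myristoyloxy)-12'-apo-β-caroten-12'-al]
Conditions: 1,2-epoxybutane/EtOH, reflux; then I2 (cat.), CH2Cl2, rt; chromatography (excess 13 recovered)
Reagents that add atoms: none
Why: Wittig olefination under base-free epoxide conditions (bromide opens epoxybutane to the alkoxide that forms the ylide) spares the fatty ester, excess symmetrical dialdehyde and the lower electrophilicity of the vinylogous product aldehyde favour mono-olefination, and iodine equilibration converts the 11Z isomer to all-E.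

Step 7
Reactants: 7 (3E,5E,8S)-8-hydroxy-6,10-dimethylundeca-3,5,10-trien-2-one; 15 hexadecanoic (palmitic) acid
Product: 16 (3E,5E,8R)-6,10-dimethyl-2-oxoundeca-3,5,10-trien-8-yl hexadecanoate
Conditions: PPh3 (1.5 eq), DIAD (1.5 eq), THF, 0 °C → rt
Reagents that add atoms: none
Why: Mitsunobu esterification displaces the oxyphosphonium by palmitate with SN2 inversion, turning the (8S)-carbinol into the (8R)-palmitate that the ε-ring needs, since C3 of the β-ring and C3' of the ε-ring are spatially opposite despite both being R.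

Step 8
Reactants: 16 (3E,5E,8R)-6,10-dimethyl-2-oxoundeca-3,5,10-trien-8-yl hexadecanoate
Product: 17 (1R,4R)-3,5,5-trimethyl-4-[(1E)-3-oxobut-1-en-1-yl]cyclohex-2-en-1-yl hexadecanoate [(3R,6R)-3-(palmitoyloxy)-α-ionone]
Conditions: 85% H3PO4, toluene, 30 °C, vigorous stirring, stop at full conversion; chromatography (removes minor cis and β/γ isomers)
Reagents that add atoms: none
Why: Proposed new method: Markovnikov protonation of the isopropenyl group gives the same C1 tertiary cation as the ε-cyclase, which the Δ5 olefin captures 6-endo through a chair transition state with the C3 palmitoyloxy group equatorial (an axial ester would clash 1,3-diaxially with a C1 methyl) and the E-dienone chain equatorial, so C6 is set trans to C3 as (3R,6R) by 1,3-induction, and under these weakly acidic kinetic conditions the C5 cation loses H-4 to give the ε-olefin; the closest known reaction is the H3PO4-mediated cation–olefin cyclisation of pseudoionone to α-ionone.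

Step 9
Reactants: 17 (3R,6R)-3-(palmitoyloxy)-α-ionone
Product: 19 [(2E,4E)-3-methyl-5-[(1R,4R)-2,6,6-trimethyl-4-(hexadecanoyloxy)cyclohex-2-en-1-yl]penta-2,4-dien-1-yl]triphenylphosphonium bromide, via vinylcarbinol magnesium alkoxide 18 (not isolated)
Conditions: CH2=CHMgBr (1.2 eq), THF, −78 °C; then PPh3·HBr (2.5 eq), CH2Cl2, −78 → 0 °C; triturate
Reagents that add atoms: vinylmagnesium bromide, C=C[Mg]Br; triphenylphosphine hydrobromide, [Br-].c1ccc(cc1)[PH+](c1ccccc1)c1ccccc1
Why: The same Grignard 1,2-addition/SN1′ phosphonium salt formation as in step 5 applies, and the buffered acidity of PPh3·HBr ionises the tertiary bis-allylic carbinol but not the secondary allylic palmitate, so C3' and C6' are retained.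

Step 10
Reactants: 14 (3R)-3-(myristoyloxy)-12'-apo-β-caroten-12'-al; 19 ε-C15 phosphonium bromide (1.2 eq)
Product: 20 (3R,3'R,6'R)-β,ε-carotene-3,3'-diol 3-tetradecanoate 3'-hexadecanoate (CNP0230054.1)
Conditions: 1,2-epoxybutane/EtOH, reflux; then n-heptane, reflux; crystallise
Reagents that add atoms: none
Why: The second epoxide-mediated Wittig olefination forms C11'=C12' without base-sensitive intermediates, and heating in heptane converts the strained 11'Z isomer to the all-E polyene with no stereocentre affected.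

**Compound list**
1 | (S)-epichlorohydrin | ClC[C@@H]1CO1 | starting material
2 | bromomagnesium (2S)-1-chloro-4-methylpent-4-en-2-olate | ClC[C@@H](O[Mg]Br)CC(C)=C | intermediate
3 | (S)-2-(2-methylprop-2-en-1-yl)oxirane | C=C(C)C[C@H]1CO1 | intermediate
4 | (4S)-2-methylhept-1-en-6-yn-4-ol | C#CC[C@@H](O)CC(C)=C | intermediate
5 | (E)-4-chlorobut-3-en-2-one | CC(=O)/C=C/Cl | starting material
6 | dimethylaluminium alkoxide of (4S,1E)-1-(dimethylalumanyl)-2,6-dimethylhepta-1,6-dien-4-ol | C[Al](C)/C=C(\C)C[C@@H](O[Al](C)C)CC(C)=C | intermediate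
7 | (3E,5E,8S)-8-hydroxy-6,10-dimethylundeca-3,5,10-trien-2-one | CC(=O)/C=C/C=C(\C)C[C@@H](O)CC(C)=C | intermediate
8 | tetradecanoyl chloride | CCCCCCCCCCCCCC(=O)Cl | starting material
9 | (3E,5E,8S)-6,10-dimethyl-2-oxoundeca-3,5,10-trien-8-yl tetradecanoate | CC(=O)/C=C/C=C(\C)C[C@@H](OC(=O)CCCCCCCCCCCCC)CC(C)=C | intermediate
10 | (1R)-3,5,5-trimethyl-4-[(1E)-3-oxobut-1-en-1-yl]cyclohex-3-en-1-yl tetradecanoate | CC(=O)/C=C/C1=C(C)C[C@@H](OC(=O)CCCCCCCCCCCCC)CC1(C)C | intermediate
11 | bromomagnesium (1E)-3-methyl-1-[(4R)-2,6,6-trimethyl-4-(tetradecanoyloxy)cyclohex-1-en-1-yl]penta-1,4-dien-3-olate (C9 epimers) | C=CC(C)(O[Mg]Br)/C=C/C1=C(C)C[C@@H](OC(=O)CCCCCCCCCCCCC)CC1(C)C | intermediate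
12 | [(2E,4E)-3-methyl-5-[(4R)-2,6,6-trimethyl-4-(tetradecanoyloxy)cyclohex-1-en-1-yl]penta-2,4-dien-1-yl]triphenylphosphonium bromide | [Br-].c1ccccc1[P+](c1ccccc1)(c1ccccc1)C/C=C(C)/C=C/C1=C(C)C[C@@H](OC(=O)CCCCCCCCCCCCC)CC1(C)C | intermediate
13 | (2E,4E,6E)-2,7-dimethylocta-2,4,6-trienedial | O=C/C(C)=C/C=C/C=C(C)/C=O | starting material
14 | (2E,4E,6E,8E,10E,12E)-2,7,11-trimethyl-13-[(4R)-2,6,6-trimethyl-4-(tetradecanoyloxy)cyclohex-1-en-1-yl]trideca-2,4,6,8,10,12-hexaenal | O=C/C(C)=C/C=C/C=C(C)/C=C/C=C(C)/C=C/C1=C(C)C[C@@H](OC(=O)CCCCCCCCCCCCC)CC1(C)C | intermediate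
15 | hexadecanoic acid | CCCCCCCCCCCCCCCC(=O)O | starting material
16 | (3E,5E,8R)-6,10-dimethyl-2-oxoundeca-3,5,10-trien-8-yl hexadecanoate | CC(=O)/C=C/C=C(\C)C[C@H](OC(=O)CCCCCCCCCCCCCCC)CC(C)=C | intermediate
17 | (1R,4R)-3,5,5-trimethyl-4-[(1E)-3-oxobut-1-en-1-yl]cyclohex-2-en-1-yl hexadecanoate | CCCCCCCCCCCCCCCC(=O)O[C@H]1C=C(C)[C@H](/C=C/C(C)=O)C(C)(C)C1 | intermediate
18 | bromomagnesium (1E)-3-methyl-1-[(1R,4R)-2,6,6-trimethyl-4-(hexadecanoyloxy)cyclohex-2-en-1-yl]penta-1,4-dien-3-olate (C9' epimers) | CCCCCCCCCCCCCCCC(=O)O[C@H]1C=C(C)[C@H](/C=C/C(C)(O[Mg]Br)C=C)C(C)(C)C1 | intermediate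
19 | [(2E,4E)-3-methyl-5-[(1R,4R)-2,6,6-trimethyl-4-(hexadecanoyloxy)cyclohex-2-en-1-yl]penta-2,4-dien-1-yl]triphenylphosphonium bromide | [Br-].CCCCCCCCCCCCCCCC(=O)O[C@H]1C=C(C)[C@H](/C=C/C(C)=C/C[P+](c2ccccc2)(c2ccccc2)c2ccccc2)C(C)(C)C1 | intermediate
20 | (3R,3'R,6'R)-β,ε-carotene-3,3'-diol 3-tetradecanoate 3'-hexadecanoate | CCCCCCCCCCCCCCCC(=O)O[C@H]1C=C(C)[C@H](/C=C/C(C)=C/C=C/C(C)=C/C=C/C=C(C)/C=C/C=C(C)/C=C/C2=C(C)C[C@@H](OC(=O)CCCCCCCCCCCCC)CC2(C)C)C(C)(C)C1 | target

**Totals**
Total step count: 10. Longest linear sequence: 7 steps (1 → 2 → 3 → 4 → 5 → 6 → 10, from compound 1).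

**Three steps most likely to fail**

Step 2. The β-chloroenone may be methylated by residual alane or polymerise before it couples. Fallback: set out from 4, run the same carboalumination but quench the alane with iodine and isolate (4S,1E)-1-iodo-2,6-dimethylhepta-1,6-dien-4-ol F1. Then join F1 to methyl vinyl ketone in a Heck reaction (Pd(OAc)2, K2CO3, Bu4NCl, DMF, 50 °C). This forms the C3=C4 bond by C–H vinylation instead of organometallic cross-coupling and comes back to the route at 7.

Step 4. The ester must survive concentrated H2SO4: the ester carbonyl can trap the C1 cation as an acyloxonium ion, and the transient ε-olefin isomer is an allylic ester that can ionise and eliminate. Fallback: set out from 7 and cyclise the free carbinol (MeSO3H, CH2Cl2, 0 °C) to (E)-4-[(4R)-4-hydroxy-2,6,6-trimethylcyclohex-1-en-1-yl]but-3-en-2-one F2, so that no acyl group is present during ring closure. Then acylate F2 with 8 (pyridine, DMAP) to come back at 10.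

Step 8. Several things can go wrong here:
- the palmitate carbonyl can intercept the C1 cation as a dioxanylium ion (expected to re-ionise like a protonated tert-alkyl ester, but it may divert material);
- the 1,3-induction may give a modest trans:cis ratio;
- β/γ olefin isomers may form;
- the product is an acid-sensitive allylic ester.

Fallback: set out from 7 and invert it under Mitsunobu conditions with 4-nitrobenzoic acid to (3E,5E,8R)-6,10-dimethyl-2-oxoundeca-3,5,10-trien-8-yl 4-nitrobenzoate F3. Cyclise F3 with H3PO4 to (1R,4R)-3,5,5-trimethyl-4-[(1E)-3-oxobut-1-en-1-yl]cyclohex-2-en-1-yl 4-nitrobenzoate F4; the electron-poor aroyl group is a poor neighbouring group, resists allylic ionisation, and should allow the trans isomer to be purified by recrystallisation. Remove the auxiliary ester (K2CO3, MeOH, 0 °C) to give (E)-4-[(1R,4R)-4-hydroxy-2,6,6-trimethylcyclohex-2-en-1-yl]but-3-en-2-one F5, and esterify F5 with 15 (DCC, DMAP) to come back at 17.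

**Further compounds**
F1 | step 2 | (4S,1E)-1-iodo-2,6-dimethylhepta-1,6-dien-4-ol | I/C=C(\C)C[C@@H](O)CC(C)=C
F2 | step 4 | (E)-4-[(4R)-4-hydroxy-2,6,6-trimethylcyclohex-1-en-1-yl]but-3-en-2-one | CC(=O)/C=C/C1=C(C)C[C@@H](O)CC1(C)C
F3 | step 8 | (3E,5E,8R)-6,10-dimethyl-2-oxoundeca-3,5,10-trien-8-yl 4-nitrobenzoate | CC(=O)/C=C/C=C(\C)C[C@H](OC(=O)c1ccc(cc1)[N+](=O)[O-])CC(C)=C
F4 | step 8 | (1R,4R)-3,5,5-trimethyl-4-[(1E)-3-oxobut-1-en-1-yl]cyclohex-2-en-1-yl 4-nitrobenzoate | O=C(O[C@H]1C=C(C)[C@H](/C=C/C(C)=O)C(C)(C)C1)c1ccc(cc1)[N+](=O)[O-]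
F5 | step 8 | (E)-4-[(1R,4R)-4-hydroxy-2,6,6-trimethylcyclohex-2-en-1-yl]but-3-en-2-one | O[C@H]1C=C(C)[C@H](/C=C/C(C)=O)C(C)(C)C1
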